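## Retrosynthetic overview

1. Oxirane ⇐ silyl-protected (1S)-chlorohydrin on C10, closed by fluoride in the last step; methacrylate ⇐ 9α-OH; acrolein ⇐ SeO2 oxidation of a C5 isopropenyl group.
2. cis-Fused α-methylene-γ-lactone ⇐ C9 ketone carrying a C7 acrylic acid (C8 enolate iodination, intramolecular SN2); acrylic acid ⇐ C7 ethynyl group (Markovnikov hydrocarboxylation).
3. C5, C10 and C1 ⇐ one three-component coupling on a 2-methyl enone: isopropenyl conjugate addition, then enolate aldol with chloroacetaldehyde.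
4. C7 and the enone ⇐ 4-methoxy-2-methylphenol: oxidative dearomatisation to the quinone monoketal and, in the same flask, enantioselective conjugate alkynylation.
5. Ring order: the carbocycle is the former benzene ring (never closed); lactone ring in step 7; oxirane in step 11.

Numbering used below: ring carbons carry elemane numbers, C9 (former phenol carbon), C10 (methyl-bearing), C5, C6 (former C–OMe carbon), C7, C8; side-chain carbons are C1–C2 on C10, C4/C3/C15 on C5, C11/C12/C13 on C7. With C9→C8→C7→C6→C5→C10 drawn clockwise, β points to the viewer and α away. The target is 9α-O, 8α-O, 7α-C, 6β-OH, 5β-C, 10β-CH3, 10α-oxiranyl, (1S).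

Assumption: the (R)-ligand is written for step 1 by analogy with rhodium/bisphosphine conjugate additions to cyclohexenones; if this substrate gives the (5S) adduct the (S)-ligand is used, and the target is drawn as the open hydroxy aldehyde although it may equilibrate with its cyclic hemiacetal.

## Route

Step 1
Reactants: 1 4-methoxy-2-methylphenol; 2 (triisopropylsilyl)acetylene
Product: 4 (5R)-4,4-dimethoxy-2-methyl-5-[(triisopropylsilyl)ethynyl]cyclohex-2-en-1-one, via quinone monoketal 3 (not isolated)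
Conditions: PhI(OAc)2 (1.05 equiv), MeOH, 0 °C; evaporate (PhMe chase); then 2 (1.5 equiv), [Rh(OAc)(C2H4)2]2 (2.5 mol%), (R)-DTBM-SEGPHOS (6 mol%), 1,4-dioxane, 60 °C
Reagents that add atoms: methanol (CO)
Why: Proposed new method: trivalent-iodine oxidation of the p-methoxyphenol in methanol (oxidative dearomatisation) gives the quinone monoketal, and a monovalent rhodium acetylide formed from 2 inserts only into the unsubstituted enone (the 2-methyl enone is inert), from the face set by the bisphosphine, which fixes C7; the closest known reactions are quinone monoketal formation with PhI(OAc)2 and the Hayashi–Nishimura asymmetric conjugate alkynylation of cyclic enones.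

Step 2
Reactants: 4 (5R)-4,4-dimethoxy-2-methyl-5-[(triisopropylsilyl)ethynyl]cyclohex-2-en-1-one; 5 isopropenylmagnesium bromide; 6 chloroacetaldehyde (anhydrous, freshly distilled)
Product: 9 9-oxo-6,6-dimethoxy-7α-[(triisopropylsilyl)ethynyl]-5β-isopropenyl-10β-methyl-10α-[(1S)-1-(tert-butyldimethylsilyloxy)-2-chloroethyl]cyclohexane, via magnesium enolate 7 (not isolated), via magnesium aldolate 8 (not isolated)
Conditions: 5 (1.3 equiv), CuBr·SMe2 (20 mol%), THF, −78 → −40 °C; 6 (1.5 equiv), −78 °C; then TBSOTf (1.5 equiv), −78 → −20 °C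
Reagents that add atoms: tert-butyldimethylsilyl triflate (CC(C)(C)[Si](C)(C)OS(=O)(=O)C(F)(F)F)
Why: Copper-catalysed conjugate addition puts the isopropenyl group on C5 trans to the C7 substituent (3,5-trans rule), the enolate then adds to the aldehyde anti to that group through a Zimmerman–Traxler chair with CH2Cl equatorial, which sets C10 and the (1S) carbinol, and in-flask O-silylation stops retro-aldol and early oxirane closure.

Step 3
Reactants: 9 9-oxo-6,6-dimethoxy-7α-[(triisopropylsilyl)ethynyl]-5β-isopropenyl-10β-methyl-10α-[(1S)-1-(tert-butyldimethylsilyloxy)-2-chloroethyl]cyclohexane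
Product: 11 7α-ethynyl-5β-isopropenyl-10β-methyl-10α-[(1S)-1-(tert-butyldimethylsilyloxy)-2-chloroethyl]cyclohexane-6,9-dione, via silver acetylide 10 (not isolated)
Conditions: AgF (1.5 equiv), MeOH, rt, dark; then 1 M HCl, THF, 0 °C; used at once
Reagents that add atoms: water (O)
Why: Silver fluoride cleaves the C(sp)–Si bond (protodesilylation via the silver acetylide) without touching the O-silyl ether, dilute acid protonates the acetylide and hydrolyses the dimethyl ketal, and rearomatisation is impossible because C10 is quaternary; no stereocenter is formed.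

Step 4
Reactants: 11 7α-ethynyl-5β-isopropenyl-10β-methyl-10α-[(1S)-1-(tert-butyldimethylsilyloxy)-2-chloroethyl]cyclohexane-6,9-dione
Product: 12 6β-hydroxy-7α-ethynyl-5β-isopropenyl-10β-methyl-10α-[(1S)-1-(tert-butyldimethylsilyloxy)-2-chloroethyl]cyclohexan-9-one
Conditions: LiBH(s-Bu)3 (1.05 equiv), THF, −78 °C; then H2O
Reagents that add atoms: none
Why: The bulky hydride reduces the C6 ketone in preference to the neopentyl C9 ketone and enters from the α face (anti to the β-isopropenyl on C5 and the axial 10β-methyl, past only the rod-like ethynyl group), giving the axial 6β-alcohol (diastereoselective ketone reduction by equatorial attack).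

Step 5
Reactants: 12 6β-hydroxy-7α-ethynyl-5β-isopropenyl-10β-methyl-10α-[(1S)-1-(tert-butyldimethylsilyloxy)-2-chloroethyl]cyclohexan-9-one
Product: 13 6β-(tert-butyldimethylsilyloxy)-7α-ethynyl-5β-isopropenyl-10β-methyl-10α-[(1S)-1-(tert-butyldimethylsilyloxy)-2-chloroethyl]cyclohexan-9-one
Conditions: TBSOTf, 2,6-lutidine, CH2Cl2, −40 → 0 °C
Reagents that add atoms: tert-butyldimethylsilyl triflate (CC(C)(C)[Si](C)(C)OS(=O)(=O)C(F)(F)F)
Why: Silyl ether formation masks O6 so that it cannot take part in the palladium carbonylation or lactonise onto C12 (alcohol silylation; no stereocenter).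

Step 6
Reactants: 13 6β-(tert-butyldimethylsilyloxy)-7α-ethynyl-5β-isopropenyl-10β-methyl-10α-[(1S)-1-(tert-butyldimethylsilyloxy)-2-chloroethyl]cyclohexan-9-one
Product: 14 2-[6β-(tert-butyldimethylsilyloxy)-5β-isopropenyl-10β-methyl-9-oxo-10α-[(1S)-1-(tert-butyldimethylsilyloxy)-2-chloroethyl]cyclohex-7α-yl]acrylic acid
Conditions: Pd2(dba)3 (2.5 mol%), Xantphos (10 mol%), HCO2H (3 equiv), Ac2O (20 mol%), PhMe, 80 °C
Reagents that add atoms: formic acid (OC=O)
Why: A palladium hydride formed from zerovalent palladium and formic acid adds to the terminal alkyne in the Markovnikov sense and CO from formic acid is inserted, giving the 2-substituted acrylic acid (palladium-catalysed hydrocarboxylation of alkynes); the alkenes and the alkyl chloride are far slower and no stereocenter is touched.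

Step 7
Reactants: 14 2-[6β-(tert-butyldimethylsilyloxy)-5β-isopropenyl-10β-methyl-9-oxo-10α-[(1S)-1-(tert-butyldimethylsilyloxy)-2-chloroethyl]cyclohex-7α-yl]acrylic acid
Product: 17 9-oxo-12,8α-olide (cis-fused α-methylene-γ-lactone) with 6β-OTBS 5β-isopropenyl 10β-methyl 10α-[(1S)-1-(tert-butyldimethylsilyloxy)-2-chloroethyl], via dilithium enolate carboxylate 15 (not isolated), via iodo ketone 16 (not isolated)
Conditions: LiN(SiMe3)2 (2.2 equiv), THF, −78 °C; I2 (1.05 equiv), −78 → 0 °C
Reagents that add atoms: none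
Why: The C9 ketone can enolise only toward C8, the enolate is iodinated on the β face anti to the C7 substituent, and the tethered carboxylate displaces iodide by intramolecular SN2 with inversion, so the new C8–O bond is forced cis to C7–C11 (oxidative α-lactonisation of a δ-keto acid).

Step 8
Reactants: 17 9-oxo-12,8α-olide with 6β-OTBS 5β-isopropenyl 10β-methyl 10α-[(1S)-1-(tert-butyldimethylsilyloxy)-2-chloroethyl]
Product: 18 9α-hydroxy-12,8α-olide with 6β-OTBS 5β-isopropenyl 10β-methyl 10α-[(1S)-1-(tert-butyldimethylsilyloxy)-2-chloroethyl]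
Conditions: NaBH4, CeCl3·7H2O, MeOH, −78 °C
Reagents that add atoms: none
Why: Luche reduction is 1,2-selective so the α-methylene lactone survives, and hydride comes from the convex β face, anti to the C8–O bond and to the bulky 10α side chain, giving the 9α-alcohol cis to O8.

Step 9
Reactants: 18 9α-hydroxy-12,8α-olide with 6β-OTBS 5β-isopropenyl 10β-methyl 10α-[(1S)-1-(tert-butyldimethylsilyloxy)-2-chloroethyl]
Product: 19 9α-methacryloyloxy-12,8α-olide with 6β-OTBS 5β-isopropenyl 10β-methyl 10α-[(1S)-1-(tert-butyldimethylsilyloxy)-2-chloroethyl]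
Conditions: methacrylic anhydride, DMAP, Et3N, CH2Cl2, rt
Reagents that add atoms: methacrylic anhydride (CC(=C)C(=O)OC(=O)C(C)=C)
Why: DMAP-catalysed acylation of the only free hydroxyl (Steglich-type esterification); the alcohol oxygen is the nucleophile, so C9 keeps its configuration.

Step 10
Reactants: 19 9α-methacryloyloxy-12,8α-olide with 6β-OTBS 5β-isopropenyl 10β-methyl 10α-[(1S)-1-(tert-butyldimethylsilyloxy)-2-chloroethyl]
Product: 21 9α-methacryloyloxy-12,8α-olide with 6β-OTBS 5β-(3-oxoprop-1-en-2-yl) 10β-methyl 10α-[(1S)-1-(tert-butyldimethylsilyloxy)-2-chloroethyl], via allylic alcohol 20 (not isolated)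
Conditions: SeO2 (0.5 equiv), t-BuOOH (3 equiv), CH2Cl2, rt; then MnO2, CH2Cl2, rt
Reagents that add atoms: tert-butyl hydroperoxide (CC(C)(C)OO); selenium dioxide (O=[Se]=O)
Why: Riley allylic oxidation (ene reaction then [2,3] shift) attacks the methyl of the electron-rich 1,1-disubstituted isopropenyl group, while the acrylate-type alkenes are electron-poor; MnO2 then takes the allylic alcohol to the enal, and no stereocenter is involved.

Step 11
Reactants: 21 9α-methacryloyloxy-12,8α-olide with 6β-OTBS 5β-(3-oxoprop-1-en-2-yl) 10β-methyl 10α-[(1S)-1-(tert-butyldimethylsilyloxy)-2-chloroethyl]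
Product: 23 target CNP0124638.3, via chloro alkoxide 22 (not isolated)
Conditions: Bu4NF (3 equiv), THF, 0 °C, short reaction time; pH 7 buffer quench
Reagents that add atoms: none
Why: Fluoride cleaves both silyl ethers and the C1 alkoxide closes the oxirane by 3-exo-tet Williamson displacement of the primary chloride, with retention at C1 because the C1–O bond is untouched (fluoride-triggered epoxide formation from a silylated halohydrin).

## Compound list

1 | 4-methoxy-2-methylphenol | Cc1cc(OC)ccc1O | starting material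
2 | (triisopropylsilyl)acetylene | C#C[Si](C(C)C)(C(C)C)C(C)C | starting material
3 | 4,4-dimethoxy-2-methylcyclohexa-2,5-dien-1-one (quinone monoketal) | CC1=CC(OC)(OC)C=CC1=O | intermediate
4 | (5R)-4,4-dimethoxy-2-methyl-5-[(triisopropylsilyl)ethynyl]cyclohex-2-en-1-one (C1 = C9, C2 = C10, C3 = C5, C4 = C6, C5 = C7, C6 = C8; alkyne 7α) | O=C1C[C@H](C#C[Si](C(C)C)(C(C)C)C(C)C)C(OC)(OC)C=C1C | intermediate
5 | isopropenylmagnesium bromide | CC(=C)[Mg]Br | starting material
6 | chloroacetaldehyde | ClCC=O | starting material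
7 | bromomagnesium C9=C10 enolate of the 5β-isopropenyl adduct (7α-silylethynyl, 6,6-dimethoxy) | Br[Mg]OC=1C[C@H](C#C[Si](C(C)C)(C(C)C)C(C)C)C(OC)(OC)[C@@H](C(C)=C)C=1C | intermediate
8 | bromomagnesium aldolate: 9-ketone with 10β-methyl and 10α-[(1S)-2-chloro-1-(bromomagnesiooxy)ethyl] | O=C1C[C@H](C#C[Si](C(C)C)(C(C)C)C(C)C)C(OC)(OC)[C@@H](C(C)=C)[C@]1(C)[C@H](O[Mg]Br)CCl | intermediate
9 | 9-oxo-6,6-dimethoxy-7α-[(triisopropylsilyl)ethynyl]-5β-isopropenyl-10β-methyl-10α-[(1S)-1-(tert-butyldimethylsilyloxy)-2-chloroethyl]cyclohexane | O=C1C[C@H](C#C[Si](C(C)C)(C(C)C)C(C)C)C(OC)(OC)[C@@H](C(C)=C)[C@]1(C)[C@H](O[Si](C)(C)C(C)(C)C)CCl | intermediate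
10 | silver acetylide of 9 (C–Si replaced by C–Ag, ketal intact) | O=C1C[C@H](C#C[Ag])C(OC)(OC)[C@@H](C(C)=C)[C@]1(C)[C@H](O[Si](C)(C)C(C)(C)C)CCl | intermediate
11 | 7α-ethynyl-5β-isopropenyl-10β-methyl-10α-[(1S)-1-(tert-butyldimethylsilyloxy)-2-chloroethyl]cyclohexane-6,9-dione | O=C1C[C@H](C#C)C(=O)[C@@H](C(C)=C)[C@]1(C)[C@H](O[Si](C)(C)C(C)(C)C)CCl | intermediate
12 | 6β-hydroxy-9-ketone (7α-ethynyl, 5β-isopropenyl, 10β-methyl, 10α-[(1S)-1-OTBS-2-chloroethyl]) | O=C1C[C@H](C#C)[C@@H](O)[C@@H](C(C)=C)[C@]1(C)[C@H](O[Si](C)(C)C(C)(C)C)CCl | intermediate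
13 | 6β-OTBS-9-ketone (7α-ethynyl, 5β-isopropenyl, 10β-methyl, 10α-[(1S)-1-OTBS-2-chloroethyl]) | O=C1C[C@H](C#C)[C@@H](O[Si](C)(C)C(C)(C)C)[C@@H](C(C)=C)[C@]1(C)[C@H](O[Si](C)(C)C(C)(C)C)CCl | intermediate
14 | 7α-(1-carboxyvinyl)-9-ketone (6β-OTBS, 5β-isopropenyl, 10β-methyl, 10α-[(1S)-1-OTBS-2-chloroethyl]) | O=C1C[C@H](C(=C)C(=O)O)[C@@H](O[Si](C)(C)C(C)(C)C)[C@@H](C(C)=C)[C@]1(C)[C@H](O[Si](C)(C)C(C)(C)C)CCl | intermediate
15 | dilithium C8=C9 enolate carboxylate of 14 | [Li+].[Li+].[O-]C1=C[C@H](C(=C)C(=O)[O-])[C@@H](O[Si](C)(C)C(C)(C)C)[C@@H](C(C)=C)[C@]1(C)[C@H](O[Si](C)(C)C(C)(C)C)CCl | intermediate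
16 | 8β-iodo-9-ketone lithium carboxylate | [Li+].O=C1[C@@H](I)[C@H](C(=C)C(=O)[O-])[C@@H](O[Si](C)(C)C(C)(C)C)[C@@H](C(C)=C)[C@]1(C)[C@H](O[Si](C)(C)C(C)(C)C)CCl | intermediate
17 | 9-oxo-12,8α-olide: cis-fused α-methylene-γ-lactone (6β-OTBS, 5β-isopropenyl, 10β-methyl, 10α-[(1S)-1-OTBS-2-chloroethyl]) | O=C1[C@@H]2OC(=O)C(=C)[C@@H]2[C@@H](O[Si](C)(C)C(C)(C)C)[C@@H](C(C)=C)[C@]1(C)[C@H](O[Si](C)(C)C(C)(C)C)CCl | intermediate
18 | 9α-hydroxy-12,8α-olide (otherwise as 17) | O[C@@H]1[C@@H]2OC(=O)C(=C)[C@@H]2[C@@H](O[Si](C)(C)C(C)(C)C)[C@@H](C(C)=C)[C@]1(C)[C@H](O[Si](C)(C)C(C)(C)C)CCl | intermediate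
19 | 9α-methacryloyloxy-12,8α-olide (otherwise as 17) | C=C(C)C(=O)O[C@@H]1[C@@H]2OC(=O)C(=C)[C@@H]2[C@@H](O[Si](C)(C)C(C)(C)C)[C@@H](C(C)=C)[C@]1(C)[C@H](O[Si](C)(C)C(C)(C)C)CCl | intermediate
20 | allylic alcohol: 5β-(3-hydroxyprop-1-en-2-yl) analogue of 19 | C=C(C)C(=O)O[C@@H]1[C@@H]2OC(=O)C(=C)[C@@H]2[C@@H](O[Si](C)(C)C(C)(C)C)[C@@H](C(=C)CO)[C@]1(C)[C@H](O[Si](C)(C)C(C)(C)C)CCl | intermediate
21 | enal: 5β-(3-oxoprop-1-en-2-yl) analogue of 19 | C=C(C)C(=O)O[C@@H]1[C@@H]2OC(=O)C(=C)[C@@H]2[C@@H](O[Si](C)(C)C(C)(C)C)[C@@H](C(=C)C=O)[C@]1(C)[C@H](O[Si](C)(C)C(C)(C)C)CCl | intermediate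
22 | tetrabutylammonium (1S)-2-chloro-1-oxidoethyl compound (6β-OH free, both silyl groups removed) | C=C(C)C(=O)O[C@@H]1[C@@H]2OC(=O)C(=C)[C@@H]2[C@@H](O)[C@@H](C(=C)C=O)[C@]1(C)[C@H]([O-])CCl.CCCC[N+](CCCC)(CCCC)CCCC | intermediate
23 | CNP0124638.3: 9α-methacryloyloxy-6β-hydroxy-12,8α-olide with 5β-(3-oxoprop-1-en-2-yl), 10β-methyl, 10α-[(1S)-oxiranyl] | C=C(C)C(=O)O[C@@H]1[C@@H]2OC(=O)C(=C)[C@@H]2[C@@H](O)[C@@H](C(=C)C=O)[C@]1(C)[C@H]1CO1 | target

## Step count and weak points

Total step count: 11. Longest linear sequence: 11 steps (1 → 23).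

Step 1 is the most exposed. The rhodium acetylide must insert at a β-carbon flanked by the ketal, the enantioselectivity on this substrate is untested, and 3 or 4 can rearomatise with traces of acid at 60 °C. The fallback sets out from 3, isolated after the oxidation of 1 by bicarbonate work-up. The rhodium C–H alkynylation is replaced by a nickel-catalysed enantioselective conjugate addition of the preformed aluminium acetylide Me2AlC≡CSiMe3 (Ni(acac)2, chiral cyano-bis(oxazoline) ligand, 0 °C), which gives the trimethylsilyl analogue F1. The coupling of step 2 applied to F1 gives the silyl-protected chlorohydrin F2. K2CO3 in MeOH followed by dilute HCl removes the C-silyl group and the ketal and brings the material back to 11.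

Step 2 is the second risk. Conjugate addition to an α-methyl enone next to a ketal may be slow, and the C1 configuration rests on one aldol transition state. The fallback sets out from 4. The same conjugate addition and aldol are run, but the mixture is quenched cold with aqueous NH4Cl and the C1-epimeric chlorohydrins F3 are isolated. Dess–Martin oxidation gives the chloromethyl ketone F4. Reduction with the (S)-Me-CBS oxazaborolidine and BH3·SMe2, with quaternary C10 as the large group and the hindered ring ketone left alone, gives the (1S)-chlorohydrin F5 under reagent control. TBSOTf and 2,6-lutidine then return to 9.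

Step 11 is the third risk. The C1 alkoxide could transfer the neighbouring methacrylate instead of closing the ring, and the alkoxides could add to the three Michael acceptors. The fallback sets out from 21. HF·pyridine buffered with pyridine removes both silyl ethers without forming an alkoxide and gives the chlorohydrin diol F6, which is isolated. Ag2O in CH2Cl2 then closes the oxirane by halide abstraction under non-basic conditions and delivers 23.

## Further compounds

F1 | step 1 | (5R)-4,4-dimethoxy-2-methyl-5-[(trimethylsilyl)ethynyl]cyclohex-2-en-1-one | O=C1C[C@H](C#C[Si](C)(C)C)C(OC)(OC)C=C1C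
F2 | step 1 | trimethylsilylethynyl analogue of 9 | O=C1C[C@H](C#C[Si](C)(C)C)C(OC)(OC)[C@@H](C(C)=C)[C@]1(C)[C@H](O[Si](C)(C)C(C)(C)C)CCl
F3 | step 2 | free chlorohydrin corresponding to 9, mixture of C1 epimers | O=C1C[C@H](C#C[Si](C(C)C)(C(C)C)C(C)C)C(OC)(OC)[C@@H](C(C)=C)[C@]1(C)C(O)CCl
F4 | step 2 | 10α-chloroacetyl ketone | O=C1C[C@H](C#C[Si](C(C)C)(C(C)C)C(C)C)C(OC)(OC)[C@@H](C(C)=C)[C@]1(C)C(=O)CCl
F5 | step 2 | (1S)-chlorohydrin with free hydroxyl | O=C1C[C@H](C#C[Si](C(C)C)(C(C)C)C(C)C)C(OC)(OC)[C@@H](C(C)=C)[C@]1(C)[C@H](O)CCl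
F6 | step 11 | desilylated chlorohydrin diol of 21 (6β-OH, (1S)-2-chloro-1-hydroxyethyl) | C=C(C)C(=O)O[C@@H]1[C@@H]2OC(=O)C(=C)[C@@H]2[C@@H](O)[C@@H](C(=C)C=O)[C@]1(C)[C@H](O)CCl
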